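**Retrosynthetic overview**
1. Jaspic acid comes from a protected core by three late operations: Negishi coupling of the C11 iodide with an aryl zinc, a Wittig reaction that converts a CH2CH2CHO arm into the homoprenyl chain, and thiolate cleavage of the aryl methyl ether and methyl ester.
2. The 4α‑Me/4β‑alkyl trans‑drimane core (C4, C5, C10 and C9 stereocentres) comes from a cis‑epoxide‑initiated chair–chair polyene bicyclisation. This is the key new step. Ring A (C4–C5) closes first, then ring B (C10–C9). The C3 oxygen is removed afterwards by Barton–McCombie, and the exocyclic Δ8(17) alkene is moved to Δ7 by Co–H isomerisation.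
3. The axial (4β) placement of the larger chain requires that chain to sit cis to C2 on the epoxide. A Sharpless cis‑epoxy tosylate (from a Z‑allylic alcohol made by propyne carbomagnesiation) is therefore coupled to the (E,E)‑8‑chlorogeranyl TBS ether through its allylic Grignard (from geraniol by SeO2 oxidation).
4. The terminal alkene of the C4 chain is masked as CH2CH2CH2OTBDPS. Left free, it would trap the C10 cation and form an extra ring.

*Assumptions:* compounds 1, 2, 3, 7, 18 and 22 are commercial. The phenol and acid are carried as OMe and CO2Me until the last step. The absolute configuration is that of the given SMILES (10β‑Me, 5α‑H, 4β‑chain). In the cascade, E1 loss of a C17 methyl proton to the exocyclic Δ8(17) alkene 12 is assumed to predominate. Any Δ7 isomer formed alongside it is carried forward unchanged through step 9.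

---

**Step 1**
Reactants: 1 ((3‑bromopropoxy)TBDPS silane), 2 (propyne), 3 (formaldehyde)
Product: 4 ((Z)‑6‑(TBDPSO)‑3‑methylhex‑2‑en‑1‑ol)
Conditions: 1, Mg, THF (gives RMgBr); CuI (10 mol %), propyne, THF, –20 °C; then HCHO gas (from (CH2O)n), –20 °C → rt
Reagents that add atoms: propyne (CC#C) and formaldehyde (C=O), which are reactants 2 and 3
Why: Cu‑catalysed syn carbomagnesiation (Normant) of propyne puts R on the internal carbon with Mg cis to R, and the formaldehyde quench gives the Z‑trisubstituted allylic alcohol (R cis to CH2OH). No stereocentre is formed.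

**Step 2**
Reactants: 4
Product: 5 ([(2S,3R)‑3‑(3‑TBDPSO‑propyl)‑3‑methyloxiran‑2‑yl]methanol, the cis‑epoxy alcohol)
Conditions: Ti(OiPr)4 (10 mol %), L‑(+)‑DET (12 mol %), TBHP, 4 Å MS, CH2Cl2, –20 °C
Reagents that add atoms: tert‑butyl hydroperoxide, CC(C)(C)OO (supplies the epoxide O)
Why: Sharpless asymmetric epoxidation of the Z‑allylic alcohol sets both epoxide carbons. L‑(+)‑DET gives the (2S,3R) cis epoxide, which later gives the 3β‑O/10β‑Me/5α‑H series.

**Step 3**
Reactants: 5
Product: 6 (epoxy tosylate)
Conditions: TsCl, Et3N, Me3N·HCl (cat.), CH2Cl2, 0 °C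
Reagents that add atoms: p‑toluenesulfonyl chloride, Cc1ccc(cc1)S(=O)(=O)Cl
Why: Sulfonylation of the primary alcohol gives a stable SN2 electrophile. The epoxide stereocentres are untouched.

**Step 4**
Reactants: 7 (geraniol)
Product: 8 (geranyl TBS ether)
Conditions: TBSCl, imidazole, DMF, 0 °C → rt
Reagents that add atoms: tert‑butyldimethylsilyl chloride, CC(C)(C)[Si](C)(C)Cl
Why: Silyl protection makes the alcohol compatible with the later Grignard and Lewis‑acid steps.

**Step 5**
Reactants: 8
Product: 9 ((2E,6E)‑8‑(TBSO)‑2,6‑dimethylocta‑2,6‑dien‑1‑ol)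
Conditions: SeO2 (5 mol %), TBHP, salicylic acid (cat.), CH2Cl2, rt; then NaBH4, EtOH, 0 °C
Reagents that add atoms: tert‑butyl hydroperoxide, CC(C)(C)OO (supplies the hydroxyl O)
Why: Umbreit–Sharpless allylic oxidation hits the terminal methyl trans to the chain. This gives the E‑CH2OH that becomes C1, which fixes the E geometry of the later C10=C5 alkene. NaBH4 reduces any over‑oxidised aldehyde.

**Step 6**
Reactants: 9
Product: 10 ((2E,6E)‑1‑chloro‑8‑(TBSO)‑2,6‑dimethylocta‑2,6‑diene)
Conditions: MsCl, 2,4,6‑collidine, LiCl, DMF, 0 °C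
Reagents that add atoms: lithium chloride, [Li+].[Cl-]
Why: Collington–Meyers chlorination goes through the mesylate with SN2 chloride displacement, so there is no allylic transposition and both alkene geometries are kept.

**Step 7**
Reactants: 10 (as its Grignard) and 6
Product: 11 (cis‑epoxy‑polyene: (2S,3R)‑2‑[(3E,7E)‑9‑(TBSO)‑3,7‑dimethylnona‑3,7‑dien‑1‑yl]‑3‑methyl‑3‑[3‑(TBDPSO)propyl]oxirane)
Conditions: 10, Mg, THF, 0 °C (allylic Grignard); then 6, Li2CuCl4 (5 mol %), THF, –30 → 0 °C
Reagents that add atoms: none (Mg and Cu are not incorporated)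
Why: Cu‑catalysed SN2 coupling (α‑attack of the allyl Grignard at the primary tosylate) forms the C1–C2 bond while the epoxide and both alkene geometries survive. No new stereocentre forms.

**Step 8**
Reactants: 11
Product: 12 (11‑OTBS‑4α‑methyl‑4β‑[3‑(TBDPSO)propyl]drim‑8(17)‑en‑3β‑ol)
Conditions: MeAlCl2 (1.5 equiv), 2,6‑di‑tert‑butyl‑4‑methylpyridine (2 equiv), CH2Cl2, –78 °C, 1 h; then aq. NaHCO3
Reagents that add atoms: none
Why: Proposed new method: a cis‑configured, Me/alkyl‑differentiated trisubstituted epoxide is used as the terminus of an epoxy‑polyene bicyclisation, so that epoxide geometry rather than substituent size puts the larger C4 group axial (β, syn to the developing C10‑Me) and the methyl equatorial. The Lewis‑acid‑activated epoxide is opened anti (inversion at C4) by C5 of the E‑alkene in a chair transition state, where the group cis to C2 must be pseudo‑axial. The resulting C10 cation is captured anti by C9 of the second E‑alkene, giving the trans‑decalin (5α‑H, 10β‑Me, 9α‑H with CH2OTBS equatorial). The C8 cation then loses a C17 proton (E1) to give the exocyclic alkene. The closest known reaction is the Corey/Johnson oxidosqualene‑type epoxy‑polyene cation–olefin cyclisation, which has not been shown with a cis, Me/alkyl‑differentiated epoxide terminus used to create a syn‑diaxial quaternary/methyl pair.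

**Step 9**
Reactants: 12
Product: 13 (11‑OTBS‑4α‑methyl‑4β‑[3‑(TBDPSO)propyl]drim‑7‑en‑3β‑ol)
Conditions: Co(salen)Cl (3 mol %), PhSiH3 (10 mol %), PhMe, rt
Reagents that add atoms: none (isomerisation)
Why: Co–H hydrogen‑atom‑transfer isomerisation (Shenvi type) adds H• to the exocyclic CH2 (C17) to give the tertiary C8 radical. The bulky Co(II) then removes H• from the accessible C7 methylene rather than from the tertiary H‑9, which is flanked by quaternary C10 and C11. This gives the trisubstituted Δ7 alkene and leaves C9 untouched.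

**Step 10**
Reactants: 13
Product: 14 (3β‑O‑(S‑methyl xanthate) of 13)
Conditions: NaHMDS, CS2, THF, 0 °C; then MeI
Reagents that add atoms: carbon disulfide, S=C=S; methyl iodide, CI
Why: Deprotonation, CS2 addition and S‑methylation convert the hindered neopentylic secondary alcohol into a radical precursor. No stereocentre changes.

**Step 11**
Reactants: 14
Product: 15 (3‑deoxy compound, 11‑OTBS‑4α‑methyl‑4β‑[3‑(TBDPSO)propyl]drim‑7‑ene)
Conditions: Bu3SnH, AIBN, PhMe, 110 °C
Reagents that add atoms: none (hydrogen only)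
Why: Barton–McCombie deoxygenation replaces C3–O by C3–H. C3 becomes CH2, so no stereocentre is created and C4 is untouched.

**Step 12**
Reactants: 15
Product: 16 (11‑ol, TBDPS retained)
Conditions: CSA (10 mol %), MeOH/CH2Cl2 (1:1), 0 °C
Reagents that add atoms: none
Why: Acid‑catalysed methanolysis cleaves the primary TBS ether selectively over the TBDPS ether.

**Step 13**
Reactants: 16
Product: 17 (11‑iodide)
Conditions: PPh3, I2, imidazole, CH2Cl2, 0 °C → rt
Reagents that add atoms: iodine, II
Why: Appel iodination of the primary alcohol leaves both alkenes and the TBDPS ether intact.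

**Step 14**
Reactants: 17 and 18 (methyl 3‑iodo‑4‑methoxybenzoate, converted in situ to ArZnI)
Product: 19 (11‑aryl compound: methyl 4‑methoxy‑3‑{[4α‑methyl‑4β‑(3‑TBDPSO‑propyl)drim‑7‑en‑11‑yl]}benzoate)
Conditions: 18, Zn, LiCl, THF, then 17, Pd‑PEPPSI‑IPent (3 mol %), THF/NMP, 50 °C
Reagents that add atoms: none beyond reactant 18 (Zn is not incorporated)
Why: Negishi sp3–sp2 coupling forms the C11–aryl bond under mild, ester‑tolerant conditions. C9 is not involved and no new stereocentre forms.

**Step 15**
Reactants: 19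
Product: 20 (primary alcohol after TBDPS removal)
Conditions: TBAF, THF, rt
Reagents that add atoms: none
Why: Fluoride cleaves the silyl ether. The aryl ester, aryl ether and both alkenes are unaffected.

**Step 16**
Reactants: 20
Product: 21 (aldehyde OHC‑CH2CH2‑C4)
Conditions: Dess–Martin periodinane, NaHCO3, CH2Cl2, rt
Reagents that add atoms: none
Why: Dess–Martin oxidation converts the primary alcohol to the aldehyde without touching the alkenes.

**Step 17**
Reactants: 21 and 22 (isopropyltriphenylphosphonium iodide)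
Product: 23 (jaspic acid methyl ether methyl ester)
Conditions: 22, KOt‑Bu, THF, 0 °C; then 21, 0 °C → rt
Reagents that add atoms: none beyond reactant 22
Why: Wittig olefination with the non‑stabilised isopropylidene ylide converts CHO into CH=CMe2, completing the homoprenyl chain. The non‑enolisable aryl ester survives at 0 °C.

**Step 18**
Reactants: 23
Product: 24 (jaspic acid)
Conditions: NaSEt, DMF, 120 °C; then aq. HCl
Reagents that add atoms: none (both methyl groups are lost)
Why: SN2 dealkylation by thiolate cleaves the aryl methyl ether and the methyl ester together. The alkenes and all stereocentres survive.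

---

**Compound list**

| No. | Name | SMILES | Role |
|---|---|---|---|
| 1 | (3‑bromopropoxy)(tert‑butyl)diphenylsilane | BrCCCO[Si](c1ccccc1)(c1ccccc1)C(C)(C)C | starting material |
| 2 | propyne | CC#C | starting material |
| 3 | formaldehyde | C=O | starting material |
| 4 | (Z)‑6‑(TBDPSO)‑3‑methylhex‑2‑en‑1‑ol | OC/C=C(/C)CCCO[Si](c1ccccc1)(c1ccccc1)C(C)(C)C | intermediate |
| 5 | [(2S,3R)‑3‑(3‑TBDPSO‑propyl)‑3‑methyloxiran‑2‑yl]methanol | OC[C@@H]1O[C@]1(C)CCCO[Si](c1ccccc1)(c1ccccc1)C(C)(C)C | intermediate |
| 6 | epoxy tosylate of 5 | Cc1ccc(cc1)S(=O)(=O)OC[C@@H]1O[C@]1(C)CCCO[Si](c1ccccc1)(c1ccccc1)C(C)(C)C | intermediate |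
| 7 | geraniol | CC(C)=CCC/C(C)=C/CO | starting material |
| 8 | geranyl TBS ether | CC(C)=CCC/C(C)=C/CO[Si](C)(C)C(C)(C)C | intermediate |
| 9 | (2E,6E)‑8‑(TBSO)‑2,6‑dimethylocta‑2,6‑dien‑1‑ol | OC/C(C)=C/CC/C(C)=C/CO[Si](C)(C)C(C)(C)C | intermediate |
| 10 | (2E,6E)‑1‑chloro‑8‑(TBSO)‑2,6‑dimethylocta‑2,6‑diene | ClC/C(C)=C/CC/C(C)=C/CO[Si](C)(C)C(C)(C)C | intermediate |
| 11 | cis‑epoxy‑polyene (2S,3R) | CC(C)(C)[Si](C)(C)OC/C=C(\C)CC/C=C(\C)CC[C@@H]1O[C@]1(C)CCCO[Si](c1ccccc1)(c1ccccc1)C(C)(C)C | intermediate |
| 12 | 11‑OTBS‑4α‑Me‑4β‑[3‑(TBDPSO)propyl]drim‑8(17)‑en‑3β‑ol | CC(C)(C)[Si](c3ccccc3)(c3ccccc3)OCCC[C@@]1(C)[C@@H](O)CC[C@]2(C)[C@@H](CO[Si](C)(C)C(C)(C)C)C(=C)CC[C@@H]12 | intermediate |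
| 13 | 11‑OTBS‑4α‑Me‑4β‑[3‑(TBDPSO)propyl]drim‑7‑en‑3β‑ol | CC(C)(C)[Si](c3ccccc3)(c3ccccc3)OCCC[C@@]1(C)[C@@H](O)CC[C@]2(C)[C@@H](CO[Si](C)(C)C(C)(C)C)C(C)=CC[C@@H]12 | intermediate |
| 14 | 3β‑O‑(S‑methyl xanthate) of 13 | CC(C)(C)[Si](c3ccccc3)(c3ccccc3)OCCC[C@@]1(C)[C@@H](OC(=S)SC)CC[C@]2(C)[C@@H](CO[Si](C)(C)C(C)(C)C)C(C)=CC[C@@H]12 | intermediate |
| 15 | 3‑deoxy compound | CC(C)(C)[Si](c3ccccc3)(c3ccccc3)OCCC[C@@]1(C)CCC[C@]2(C)[C@@H](CO[Si](C)(C)C(C)(C)C)C(C)=CC[C@@H]12 | intermediate |
| 16 | 11‑alcohol (TBDPS retained) | CC(C)(C)[Si](c3ccccc3)(c3ccccc3)OCCC[C@@]1(C)CCC[C@]2(C)[C@@H](CO)C(C)=CC[C@@H]12 | intermediate |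
| 17 | 11‑iodide | CC(C)(C)[Si](c3ccccc3)(c3ccccc3)OCCC[C@@]1(C)CCC[C@]2(C)[C@@H](CI)C(C)=CC[C@@H]12 | intermediate |
| 18 | methyl 3‑iodo‑4‑methoxybenzoate | COC(=O)c1ccc(OC)c(I)c1 | starting material |
| 19 | 11‑aryl compound (ester/ether, TBDPS) | CC(C)(C)[Si](c3ccccc3)(c3ccccc3)OCCC[C@@]1(C)CCC[C@]2(C)[C@@H](Cc4cc(C(=O)OC)ccc4OC)C(C)=CC[C@@H]12 | intermediate |
| 20 | primary alcohol | OCCC[C@@]1(C)CCC[C@]2(C)[C@@H](Cc3cc(C(=O)OC)ccc3OC)C(C)=CC[C@@H]12 | intermediate |
| 21 | aldehyde | O=CCC[C@@]1(C)CCC[C@]2(C)[C@@H](Cc3cc(C(=O)OC)ccc3OC)C(C)=CC[C@@H]12 | intermediate |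
| 22 | isopropyltriphenylphosphonium iodide | CC(C)[P+](c1ccccc1)(c1ccccc1)c1ccccc1.[I-] | starting material |
| 23 | jaspic acid methyl ether methyl ester | CC(C)=CCC[C@@]1(C)CCC[C@]2(C)[C@@H](Cc3cc(C(=O)OC)ccc3OC)C(C)=CC[C@@H]12 | intermediate |
| 24 | jaspic acid | CC(C)=CCC[C@@]1(C)CCC[C@]2(C)[C@@H](Cc3cc(C(=O)O)ccc3O)C(C)=CC[C@@H]12 | target |

---

**Total steps:** 18. **Longest linear sequence:** 15 steps (geraniol 7 → 24, or equivalently 1 → 24).

**Three steps most likely to fail**
1. **Step 8 (proposed new bicyclisation).** The axial C4 chain is syn‑diaxial to the developing C10 cation and methyl, so ring A may close through a twist‑boat. That would give the 4‑epi or cis‑fused product, or the silyl ethers may be lost.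
   - Fallback (known chemistry): (S)‑Wieland–Miescher ketone route. Selectively ketalise the saturated (C9) ketone, then do KOt‑Bu/allyl bromide deconjugative C4 alkylation (4α‑allyl‑Δ5). Reconjugate, then alkylate again with KOt‑Bu/MeI, so that Me enters the α face and pushes the allyl group to the axial β position. Carry this through Wolff–Kishner at C3, then hydroboration/oxidation of the allyl group and the isopropylidene Wittig. Build ring B from the C9 ketone afterwards. Set 5α‑H by Mn–H hydrogen‑atom‑transfer hydrogenation of Δ5.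
2. **Step 7 (allylic Grignard with the epoxy tosylate).** The allylic Grignard can transpose, scrambling the C10=C5 geometry or attacking through the wrong carbon, and it can open the epoxide.
   - Fallback: Julia–Kocienski olefination of the epoxy aldehyde made from 5 with the PT‑sulfone of the C1 methallyl unit, to give the C2=C1 alkene. Then selectively reduce the disubstituted alkene with diimide (NBSH), which leaves the epoxide and the trisubstituted alkenes.
3. **Step 14 (Negishi coupling with the β‑branched alkyl iodide).** β‑Hydride elimination toward C9 or homocoupling may compete.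
   - Fallback: oxidise 16 to the 11‑aldehyde and add an oxazoline‑protected aryl Grignard. Then deoxygenate the benzylic alcohol by Barton–McCombie and hydrolyse the oxazoline to the acid at the end.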